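**Plan**
- Retrosynthetic cuts, in this order: (i) the C5=CH ylidene bond of the tetronic acid (ring C), by aldol and dehydration on a methyl tetronate; (ii) the bond from C4 of the central furan (ring B) to the chain CH2; (iii) the C(sp2)–CH2 bond at the methyl-bearing carbon of the chain alkene (B-alkyl Suzuki–Miyaura); (iv) the C=C(I) bond (iodo-Wittig).
- Enabling feature: ring B (O1, C2 with the CH2 to furan ring A, C3–H, C4 with the chain, C5–H) is a 2,4-disubstituted furan. It is therefore the dehydration product of a tertiary carbinol made from 5-(furan-3-ylmethyl)furan-3(2H)-one, in which C4 of ring B is the ketone carbon and C5 is an OCH2 group.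
- Forward order: ring A is bought; the furanone is built by Weinreb ynone synthesis and amine-mediated cyclisation; the chain is assembled with its Z-alkene; the key step adds the chain organocerium to the furanone and loses water, joining the fragments and making ring B aromatic; ring C is attached last.
- Stereochemistry: the (S)-methyl centre comes from an Evans allylation with the (R)-benzyl oxazolidinone; the Z-trisubstituted alkene from a Z-selective iodo-Wittig and a stereoretentive Suzuki coupling; the Z-ylidene from a thermodynamically controlled elimination.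

Key step: step 12

Remark: the target is read as (S) at the methyl-bearing carbon, Z at the chain alkene and Z at the ylidene, drawn as the 4-hydroxy tautomer; compounds 1, 3, 9, 14 and 26 are taken as catalogue compounds.

**Route**

Step 1
Reactants: 1 2-(furan-3-yl)acetic acid
Product: 2 2-(furan-3-yl)-N-methoxy-N-methylacetamide
Conditions: CDI, CH2Cl2, rt; then MeNH(OMe)·HCl, rt
Reagents that add atoms: N,O-dimethylhydroxylamine hydrochloride, CNOC.Cl
Why: Amide coupling through the acyl imidazole should give the Weinreb amide without touching ring A.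

Step 2
Reactants: 2 2-(furan-3-yl)-N-methoxy-N-methylacetamide; 3 2-(prop-2-yn-1-yloxy)tetrahydro-2H-pyran
Product: 5 1-(furan-3-yl)-5-(tetrahydro-2H-pyran-2-yloxy)pent-3-yn-2-one, via lithium acetylide 4 (not isolated)
Conditions: 3, n-BuLi, THF, −78 °C; then 2, −78 → 0 °C; aq. NH4Cl
Reagents that add atoms: none
Why: Weinreb ketone synthesis, in which the chelated tetrahedral adduct should persist until work-up so that the ynone is released only then and is not attacked a second time.

Step 3
Reactants: 5 1-(furan-3-yl)-5-(tetrahydro-2H-pyran-2-yloxy)pent-3-yn-2-one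
Product: 6 1-(furan-3-yl)-5-hydroxypent-3-yn-2-one
Conditions: PPTS (cat.), MeOH, rt
Reagents that add atoms: none
Why: Acid-catalysed transacetalisation to methanol should remove the THP group under conditions mild enough for ring A and the ynone.

Step 4
Reactants: 6 1-(furan-3-yl)-5-hydroxypent-3-yn-2-one
Product: 8 5-(furan-3-ylmethyl)furan-3(2H)-one, via enaminone 7 (not isolated)
Conditions: Et2NH, EtOH, rt; then AcOH, H2O, THF, rt
Reagents that add atoms: water, O
Why: Conjugate addition of the amine gives enaminone 7, and in aqueous acid the hydroxyl group adds to the ketone, water is lost and the iminium ion is hydrolysed, which is the established amine-mediated cyclisation of 4-hydroxyalk-2-ynones to 3(2H)-furanones and places the carbonyl group on the future C4 of ring B.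

Step 5
Reactants: 9 (R)-4-benzyl-3-propanoyl-1,3-oxazolidin-2-one
Product: 11 (R)-4-benzyl-3-[(S)-2-methylpent-4-enoyl]-1,3-oxazolidin-2-one, via sodium enolate 10 (not isolated)
Conditions: NaN(SiMe3)2, THF, −78 °C; then allyl iodide, −78 → −45 °C
Reagents that add atoms: allyl iodide, C=CCI
Why: Evans asymmetric alkylation, in which the chelated Z-enolate is attacked by allyl iodide on the face opposite the benzyl group, so the (R)-auxiliary should set the (S)-configured methyl centre.

Step 6
Reactants: 11 (R)-4-benzyl-3-[(S)-2-methylpent-4-enoyl]-1,3-oxazolidin-2-one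
Product: 12 (S)-2-methylpent-4-en-1-ol
Conditions: LiBH4, MeOH (1 equiv), Et2O, 0 °C
Reagents that add atoms: none
Why: Reductive cleavage of the N-acyl oxazolidinone by LiBH4 should give the primary alcohol without epimerisation and return the auxiliary.

Step 7
Reactants: 12 (S)-2-methylpent-4-en-1-ol
Product: 13 tert-butyl{[(S)-2-methylpent-4-en-1-yl]oxy}diphenylsilane
Conditions: TBDPSCl, imidazole, CH2Cl2, rt
Reagents that add atoms: tert-butylchlorodiphenylsilane, CC(C)(C)[Si](Cl)(c1ccccc1)c1ccccc1
Why: Silylation of the primary alcohol gives an ether that should survive the borane, acid methanolysis, t-BuLi and the organocerium step and can be removed by fluoride at the end.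

Step 8
Reactants: 14 3-[(tert-butyldimethylsilyl)oxy]propanal
Product: 15 tert-butyl{[(3Z)-4-iodopent-3-en-1-yl]oxy}dimethylsilane
Conditions: EtPPh3I, n-BuLi, THF, rt; I2, −78 °C; NaN(SiMe3)2, −20 °C; then 14, −78 °C → rt
Reagents that add atoms: ethyltriphenylphosphonium iodide, CC[P+](c1ccccc1)(c1ccccc1)c1ccccc1.[I-]; iodine, II
Why: Zhao-type Wittig olefination with the α-iodo ylide, which under salt-free kinetic control should give the alkene with iodine cis to the chain (Z).

Step 9
Reactants: 13 tert-butyl{[(S)-2-methylpent-4-en-1-yl]oxy}diphenylsilane; 15 tert-butyl{[(3Z)-4-iodopent-3-en-1-yl]oxy}dimethylsilane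
Product: 17 (3Z,8S)-1-[(tert-butyldimethylsilyl)oxy]-9-[(tert-butyldiphenylsilyl)oxy]-4,8-dimethylnon-3-ene, via alkylborane 16 (not isolated)
Conditions: 13, 9-BBN, THF, rt; then 15, PdCl2(dppf) (cat.), AsPh3, Cs2CO3, DMF/H2O, rt
Reagents that add atoms: none
Why: Anti-Markovnikov hydroboration followed by B-alkyl Suzuki–Miyaura coupling, which proceeds with retention at the alkenyl iodide, should place the new chain cis to the CH2CH2O arm and so fix the Z-trisubstituted alkene.

Step 10
Reactants: 17 (3Z,8S)-1-[(tert-butyldimethylsilyl)oxy]-9-[(tert-butyldiphenylsilyl)oxy]-4,8-dimethylnon-3-ene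
Product: 18 (3Z,8S)-9-[(tert-butyldiphenylsilyl)oxy]-4,8-dimethylnon-3-en-1-ol
Conditions: CSA (cat.), MeOH/CH2Cl2, 0 °C
Reagents that add atoms: none
Why: Acid-catalysed methanolysis should cleave the primary TBS ether much faster than the bulkier and more acid-stable TBDPS ether.

Step 11
Reactants: 18 (3Z,8S)-9-[(tert-butyldiphenylsilyl)oxy]-4,8-dimethylnon-3-en-1-ol
Product: 19 tert-butyl{[(2S,6Z)-9-iodo-2,6-dimethylnon-6-en-1-yl]oxy}diphenylsilane
Conditions: I2, PPh3, imidazole, CH2Cl2, 0 °C → rt
Reagents that add atoms: iodine, II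
Why: Appel-type iodination of the primary alcohol through its alkoxyphosphonium ion should give the homoallylic iodide without moving the alkene.

Step 12
Reactants: 19 tert-butyl{[(2S,6Z)-9-iodo-2,6-dimethylnon-6-en-1-yl]oxy}diphenylsilane; 8 5-(furan-3-ylmethyl)furan-3(2H)-one
Product: 23 tert-butyl({(2S,6Z)-9-[5-(furan-3-ylmethyl)furan-3-yl]-2,6-dimethylnon-6-en-1-yl}oxy)diphenylsilane, via alkyllithium 20 (not isolated), via alkylcerium dichloride 21 (not isolated), via tertiary carbinol 22 (not isolated)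
Conditions: 19, t-BuLi (2 equiv), Et2O/pentane, −78 °C; CeCl3, THF, −78 °C; then 8, −78 °C; then 0.5 M aq. HCl, THF, 0 °C
Reagents that add atoms: none
Why: Iodine–lithium exchange gives the primary alkyllithium 20, CeCl3 converts it into the weakly basic and strongly oxophilic organocerium 21, and this adds 1,2 to the ketone carbon of the furanone (the future C4 of ring B) to give carbinol 22; dilute acid then ionises the tertiary allylic C–O bond to a cation stabilised by the ring oxygen, and loss of a proton from the neighbouring OCH2 group gives the aromatic furan. The closest known reaction types are the Stork–Danheiser 1,2-addition of organometallics to vinylogous esters with acid work-up and the Grignard addition and dehydration of benzofuran-3(2H)-ones to 3-substituted benzofurans. No ring is closed, since ring B is already present as its keto tautomer and is only aromatised, and the carbinol centre of 22 forms as a mixture and is destroyed again, so no stereocentre is set, while the (S)-centre and the Z-alkene of 19 are remote and untouched. The step needs 1,2-addition to win over deprotonation at the OCH2 group (which would give an aromatic 3-furanolate), over deprotonation at the CH2 between the rings and over conjugate attack at the enol ether carbon, and the organocerium reagent at −78 °C is chosen for exactly this. The 2,4-pattern of ring B cannot be scrambled, because the position of the new bond is fixed by the position of the carbonyl group.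

Step 13
Reactants: 23 tert-butyl({(2S,6Z)-9-[5-(furan-3-ylmethyl)furan-3-yl]-2,6-dimethylnon-6-en-1-yl}oxy)diphenylsilane
Product: 24 (2S,6Z)-9-[5-(furan-3-ylmethyl)furan-3-yl]-2,6-dimethylnon-6-en-1-ol
Conditions: Bu4NF, THF, rt
Reagents that add atoms: none
Why: Fluoride-driven desilylation is neutral to basic and should leave the acid-sensitive bis-furan untouched.

Step 14
Reactants: 24 (2S,6Z)-9-[5-(furan-3-ylmethyl)furan-3-yl]-2,6-dimethylnon-6-en-1-ol
Product: 25 (2S,6Z)-9-[5-(furan-3-ylmethyl)furan-3-yl]-2,6-dimethylnon-6-enal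
Conditions: Dess–Martin periodinane, NaHCO3, CH2Cl2, 0 °C
Reagents that add atoms: none
Why: Buffered Dess–Martin oxidation should stop at the aldehyde and keep the α-methyl centre intact, the aldehyde being used at once.

Step 15
Reactants: 26 4-hydroxy-3-methylfuran-2(5H)-one (3-methyltetronic acid)
Product: 27 4-methoxy-3-methylfuran-2(5H)-one
Conditions: Me2SO4, K2CO3, acetone, reflux
Reagents that add atoms: dimethyl sulfate, COS(=O)(=O)OC
Why: O-Alkylation of the vinylogous acid at O4 masks the acidic hydroxyl group and leaves C5–H as the only acidic position for the aldol step.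

Step 16
Reactants: 27 4-methoxy-3-methylfuran-2(5H)-one; 25 (2S,6Z)-9-[5-(furan-3-ylmethyl)furan-3-yl]-2,6-dimethylnon-6-enal
Product: 29 5-{(2S,6Z)-9-[5-(furan-3-ylmethyl)furan-3-yl]-1-hydroxy-2,6-dimethylnon-6-en-1-yl}-4-methoxy-3-methylfuran-2(5H)-one, via lithium furanolate 28 (not isolated)
Conditions: 27, LiN(i-Pr)2, THF, −78 °C; then 25, −78 °C; aq. NH4Cl
Reagents that add atoms: none
Why: Aldol addition of the C5-lithiated methyl tetronate at −78 °C should be faster than enolisation of the aldehyde, and the two new centres (formed as a mixture) are removed in the next step.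

Step 17
Reactants: 29 5-{(2S,6Z)-9-[5-(furan-3-ylmethyl)furan-3-yl]-1-hydroxy-2,6-dimethylnon-6-en-1-yl}-4-methoxy-3-methylfuran-2(5H)-one
Product: 31 (5Z)-5-{(2S,6Z)-9-[5-(furan-3-ylmethyl)furan-3-yl]-2,6-dimethylnon-6-en-1-ylidene}-4-methoxy-3-methylfuran-2(5H)-one, via mesylate 30 (not isolated)
Conditions: MsCl, Et3N, CH2Cl2, 0 °C; then DBU, rt
Reagents that add atoms: none
Why: Mesylation and E1cB elimination through the C5 carbanion should give the thermodynamically preferred Z-ylidene, in which the chain points away from the C4 methoxy group.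

Step 18
Reactants: 31 (5Z)-5-{(2S,6Z)-9-[5-(furan-3-ylmethyl)furan-3-yl]-2,6-dimethylnon-6-en-1-ylidene}-4-methoxy-3-methylfuran-2(5H)-one
Product: 32 (5Z)-5-{(2S,6Z)-9-[5-(furan-3-ylmethyl)furan-3-yl]-2,6-dimethylnon-6-en-1-ylidene}-4-hydroxy-3-methylfuran-2(5H)-one (target)
Conditions: NaSEt, DMF, rt → 50 °C; then 0.1 M aq. HCl, 0 °C
Reagents that add atoms: none
Why: SN2 demethylation by thiolate should be easy because the leaving group is a vinylogous carboxylate, and the non-acidic conditions spare both furans and the Z-ylidene.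

**Compound list**

1 | 2-(furan-3-yl)acetic acid | OC(=O)Cc1ccoc1 | starting material
2 | 2-(furan-3-yl)-N-methoxy-N-methylacetamide | CON(C)C(=O)Cc1ccoc1 | intermediate
3 | 2-(prop-2-yn-1-yloxy)tetrahydro-2H-pyran (racemic) | C#CCOC1CCCCO1 | starting material
4 | [3-(tetrahydro-2H-pyran-2-yloxy)prop-1-yn-1-yl]lithium | [Li]C#CCOC1CCCCO1 | intermediate
5 | 1-(furan-3-yl)-5-(tetrahydro-2H-pyran-2-yloxy)pent-3-yn-2-one | O=C(Cc1ccoc1)C#CCOC1CCCCO1 | intermediate
6 | 1-(furan-3-yl)-5-hydroxypent-3-yn-2-one | O=C(Cc1ccoc1)C#CCO | intermediate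
7 | 4-(diethylamino)-1-(furan-3-yl)-5-hydroxypent-3-en-2-one | CCN(CC)C(CO)=CC(=O)Cc1ccoc1 | intermediate
8 | 5-(furan-3-ylmethyl)furan-3(2H)-one | O=C1COC(Cc2ccoc2)=C1 | intermediate
9 | (R)-4-benzyl-3-propanoyl-1,3-oxazolidin-2-one | CCC(=O)N1[C@H](Cc2ccccc2)COC1=O | starting material
10 | sodium Z-enolate of 9 | C/C=C(\[O-])N1[C@H](Cc2ccccc2)COC1=O.[Na+] | intermediate
11 | (R)-4-benzyl-3-[(S)-2-methylpent-4-enoyl]-1,3-oxazolidin-2-one | C=CC[C@H](C)C(=O)N1[C@H](Cc2ccccc2)COC1=O | intermediate
12 | (S)-2-methylpent-4-en-1-ol | C=CC[C@H](C)CO | intermediate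
13 | tert-butyl{[(S)-2-methylpent-4-en-1-yl]oxy}diphenylsilane | C=CC[C@H](C)CO[Si](c1ccccc1)(c1ccccc1)C(C)(C)C | intermediate
14 | 3-[(tert-butyldimethylsilyl)oxy]propanal | O=CCCO[Si](C)(C)C(C)(C)C | starting material
15 | tert-butyl{[(3Z)-4-iodopent-3-en-1-yl]oxy}dimethylsilane | I/C(C)=C\CCO[Si](C)(C)C(C)(C)C | intermediate
16 | 9-{(S)-5-[(tert-butyldiphenylsilyl)oxy]-4-methylpentyl}-9-borabicyclo[3.3.1]nonane | CC(C)(C)[Si](c1ccccc1)(c1ccccc1)OC[C@@H](C)CCCB1C2CCCC1CCC2 | intermediate
17 | (3Z,8S)-1-[(tert-butyldimethylsilyl)oxy]-9-[(tert-butyldiphenylsilyl)oxy]-4,8-dimethylnon-3-ene | CC(C)(C)[Si](C)(C)OCC/C=C(C)\CCC[C@H](C)CO[Si](c1ccccc1)(c1ccccc1)C(C)(C)C | intermediate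
18 | (3Z,8S)-9-[(tert-butyldiphenylsilyl)oxy]-4,8-dimethylnon-3-en-1-ol | OCC/C=C(C)\CCC[C@H](C)CO[Si](c1ccccc1)(c1ccccc1)C(C)(C)C | intermediate
19 | tert-butyl{[(2S,6Z)-9-iodo-2,6-dimethylnon-6-en-1-yl]oxy}diphenylsilane | ICC/C=C(C)\CCC[C@H](C)CO[Si](c1ccccc1)(c1ccccc1)C(C)(C)C | intermediate
20 | {(3Z,8S)-9-[(tert-butyldiphenylsilyl)oxy]-4,8-dimethylnon-3-en-1-yl}lithium | [Li]CC/C=C(C)\CCC[C@H](C)CO[Si](c1ccccc1)(c1ccccc1)C(C)(C)C | intermediate
21 | {(3Z,8S)-9-[(tert-butyldiphenylsilyl)oxy]-4,8-dimethylnon-3-en-1-yl}cerium dichloride | Cl[Ce](Cl)CC/C=C(C)\CCC[C@H](C)CO[Si](c1ccccc1)(c1ccccc1)C(C)(C)C | intermediate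
22 | 3-{(3Z,8S)-9-[(tert-butyldiphenylsilyl)oxy]-4,8-dimethylnon-3-en-1-yl}-5-(furan-3-ylmethyl)-2,3-dihydrofuran-3-ol (both epimers at the carbinol carbon) | OC1(CC/C=C(C)\CCC[C@H](C)CO[Si](c2ccccc2)(c2ccccc2)C(C)(C)C)COC(Cc2ccoc2)=C1 | intermediate
23 | tert-butyl({(2S,6Z)-9-[5-(furan-3-ylmethyl)furan-3-yl]-2,6-dimethylnon-6-en-1-yl}oxy)diphenylsilane | CC(C)(C)[Si](c1ccccc1)(c1ccccc1)OC[C@@H](C)CCC/C(C)=C\CCc1coc(Cc2ccoc2)c1 | intermediate
24 | (2S,6Z)-9-[5-(furan-3-ylmethyl)furan-3-yl]-2,6-dimethylnon-6-en-1-ol | OC[C@@H](C)CCC/C(C)=C\CCc1coc(Cc2ccoc2)c1 | intermediate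
25 | (2S,6Z)-9-[5-(furan-3-ylmethyl)furan-3-yl]-2,6-dimethylnon-6-enal | O=C[C@@H](C)CCC/C(C)=C\CCc1coc(Cc2ccoc2)c1 | intermediate
26 | 4-hydroxy-3-methylfuran-2(5H)-one (3-methyltetronic acid) | CC1=C(O)COC1=O | starting material
27 | 4-methoxy-3-methylfuran-2(5H)-one | COC1=C(C)C(=O)OC1 | intermediate
28 | lithium 4-methoxy-3-methylfuran-2-olate | [Li+].[O-]c1occ(OC)c1C | intermediate
29 | 5-{(2S,6Z)-9-[5-(furan-3-ylmethyl)furan-3-yl]-1-hydroxy-2,6-dimethylnon-6-en-1-yl}-4-methoxy-3-methylfuran-2(5H)-one (mixture at the two new centres) | COC1=C(C)C(=O)OC1C(O)[C@@H](C)CCC/C(C)=C\CCc1coc(Cc2ccoc2)c1 | intermediate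
30 | methanesulfonate of 29 | COC1=C(C)C(=O)OC1C(OS(C)(=O)=O)[C@@H](C)CCC/C(C)=C\CCc1coc(Cc2ccoc2)c1 | intermediate
31 | (5Z)-5-{(2S,6Z)-9-[5-(furan-3-ylmethyl)furan-3-yl]-2,6-dimethylnon-6-en-1-ylidene}-4-methoxy-3-methylfuran-2(5H)-one | CC1=C(OC)/C(=C/[C@@H](C)CCC/C(C)=C\CCc2coc(Cc3ccoc3)c2)OC1=O | intermediate
32 | (5Z)-5-{(2S,6Z)-9-[5-(furan-3-ylmethyl)furan-3-yl]-2,6-dimethylnon-6-en-1-ylidene}-4-hydroxy-3-methylfuran-2(5H)-one | CC1=C(O)/C(=C/[C@@H](C)CCC/C(C)=C\CCc2coc(Cc3ccoc3)c2)OC1=O | target

**Step count and risks**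

Total steps: 18. Longest linear sequence: 12 steps (5, 6, 7, 9, 10, 11, 12, 13, 14, 16, 17, 18).

Steps most likely to fail:

1. Step 12. Proton transfer from the furanone to the organometallic may outrun carbonyl addition, because deprotonation at the OCH2 group gives an aromatic 3-furanolate; the chain would then be lost by protonation. The fallback uses this same enolisation and sets out from 8 and 19. Furanone 8 with Tf2O and 2,6-di-tert-butylpyridine in CH2Cl2 at −78 °C should be sulfonylated on oxygen to give 5-(furan-3-ylmethyl)furan-3-yl trifluoromethanesulfonate F1. Iodide 19 with activated Zn dust and LiCl in THF should give {(3Z,8S)-9-[(tert-butyldiphenylsilyl)oxy]-4,8-dimethylnon-3-en-1-yl}zinc iodide F2. Negishi coupling of F1 with F2 (PdCl2(dppf), THF/NMP, 50 °C) should then give 23, where the route is rejoined.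

2. Step 18. The thiolate may add in conjugate fashion to the ylidene butenolide, or the basic medium may epimerise the allylic methyl-bearing centre before demethylation is complete. The fallback changes the oxygen protecting group so that the last step is a neutral palladium-catalysed deallylation; it sets out from 26 and 25 and returns at 32. Mitsunobu O-allylation of 26 (allyl alcohol, PPh3, DIAD, THF) should give 4-(allyloxy)-3-methylfuran-2(5H)-one F3. LiN(i-Pr)2 in THF at −78 °C should convert it into lithium 4-(allyloxy)-3-methylfuran-2-olate F4, which adds to aldehyde 25 to give the aldol adduct F5. MsCl and Et3N should give its methanesulfonate F6, and DBU the (5Z)-ylidene allyl ether F7. Pd(PPh3)4 with morpholine in THF at rt should remove the allyl group through a π-allyl complex and give 32.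

3. Step 8. Halogen exchange at the ylide stage and incomplete iodination may give non-iodinated and doubly iodinated alkenes and erode the geometric purity of the alkenyl iodide. The fallback builds the same alkene by two successive stereoselective cross-couplings; it sets out from 14 and returns at 17. Corey–Fuchs olefination of 14 (CBr4, PPh3, Et3N, CH2Cl2, 0 °C) should give tert-butyl[(4,4-dibromobut-3-en-1-yl)oxy]dimethylsilane F8. Trans-selective Negishi monomethylation (MeZnCl, PdCl2(DPEphos), THF, 0 °C → rt) should replace the bromine trans to the chain and give tert-butyl{[(3Z)-4-bromopent-3-en-1-yl]oxy}dimethylsilane F9. Suzuki–Miyaura coupling of F9 with alkylborane 16 (PdCl2(dppf), AsPh3, Cs2CO3, DMF/H2O, 50 °C), with retention, should give 17.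

**Further compounds**

F1 | step 12 | 5-(furan-3-ylmethyl)furan-3-yl trifluoromethanesulfonate | O=S(=O)(Oc1coc(Cc2ccoc2)c1)C(F)(F)F
F2 | step 12 | {(3Z,8S)-9-[(tert-butyldiphenylsilyl)oxy]-4,8-dimethylnon-3-en-1-yl}zinc iodide | I[Zn]CC/C=C(C)\CCC[C@H](C)CO[Si](c1ccccc1)(c1ccccc1)C(C)(C)C
F3 | step 18 | 4-(allyloxy)-3-methylfuran-2(5H)-one | C=CCOC1=C(C)C(=O)OC1
F4 | step 18 | lithium 4-(allyloxy)-3-methylfuran-2-olate | [Li+].[O-]c1occ(OCC=C)c1C
F5 | step 18 | 4-(allyloxy)-5-{(2S,6Z)-9-[5-(furan-3-ylmethyl)furan-3-yl]-1-hydroxy-2,6-dimethylnon-6-en-1-yl}-3-methylfuran-2(5H)-one | C=CCOC1=C(C)C(=O)OC1C(O)[C@@H](C)CCC/C(C)=C\CCc1coc(Cc2ccoc2)c1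
F6 | step 18 | methanesulfonate of F5 | C=CCOC1=C(C)C(=O)OC1C(OS(C)(=O)=O)[C@@H](C)CCC/C(C)=C\CCc1coc(Cc2ccoc2)c1
F7 | step 18 | (5Z)-4-(allyloxy)-5-{(2S,6Z)-9-[5-(furan-3-ylmethyl)furan-3-yl]-2,6-dimethylnon-6-en-1-ylidene}-3-methylfuran-2(5H)-one | CC1=C(OCC=C)/C(=C/[C@@H](C)CCC/C(C)=C\CCc2coc(Cc3ccoc3)c2)OC1=O
F8 | step 8 | tert-butyl[(4,4-dibromobut-3-en-1-yl)oxy]dimethylsilane | BrC(Br)=CCCO[Si](C)(C)C(C)(C)C
F9 | step 8 | tert-butyl{[(3Z)-4-bromopent-3-en-1-yl]oxy}dimethylsilane | Br/C(C)=C\CCO[Si](C)(C)C(C)(C)C
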